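The route cuts the exocyclic C(sp2)–CH2 bond between alkene carbon C1 of the cyclohexene ring and the benzoyloxymethyl carbon. C1 is the one ring carbon that carries bromine in the cis-dihydrodiol obtained by enzymatic dearomatization of bromobenzene. Its two carbinols become C5 and C6, and an anti osmylation adds the C3 and C4 oxygens. The key step is a protecting-group-free Stille coupling, run last. It unites the fully decorated bromocyclohexene (C3 methyl ether, C5 benzoate, free C4 and C6 hydroxyls, all four stereocentres set) with (tributylstannyl)methyl benzoate, so the whole oxygen pattern is in place before the fragments meet.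

Key step: step 8

Remark: ring positions are named with the target's numbering throughout (C1 = alkene carbon bearing CH2OBz, C2 = vinylic CH, C3 = C–OMe, C4 = C–OH, C5 = C–OBz, C6 = C–OH); diol 1 is assumed to be purchased as the single (1S,2S) enantiomer.

Step 1
Reactants: 1 (1S,2S)-3-bromocyclohexa-3,5-diene-1,2-diol
Product: 2 (3aS,7aS)-4-bromo-2,2-dimethyl-3a,7a-dihydro-1,3-benzodioxole
Conditions: Me2C(OMe)2, p-TsOH (cat.), acetone, 0 °C to rt; crude product used at once
Reagents that add atoms: 2,2-dimethoxypropane COC(C)(C)OC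
Why: Acid-catalysed transketalisation closes the cis-fused isopropylidene acetal on the syn-diol without touching a stereocentre, and 2 is carried on immediately because the diene dimerises by Diels–Alder reaction on standing.

Step 2
Reactants: 2 (3aS,7aS)-4-bromo-2,2-dimethyl-3a,7a-dihydro-1,3-benzodioxole
Product: 3 (3aS,4R,5R,7aS)-7-bromo-2,2-dimethyl-3a,4,5,7a-tetrahydro-1,3-benzodioxole-4,5-diol
Conditions: OsO4 (2 mol %), NMO, acetone/H2O (10:1), rt
Reagents that add atoms: osmium tetroxide O=[Os](=O)(=O)=O (catalytic oxygen carrier); N-methylmorpholine N-oxide C[N+]1([O-])CCOCC1; water O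
Why: Catalytic syn-dihydroxylation (OsO4/NMO) should take place at the electron-richer, unhalogenated C3=C4 alkene from the face anti to the acetonide, which sets C3 and C4 cis to each other and trans to the C5/C6 oxygens.

Step 3
Reactants: 3 (3aS,4R,5R,7aS)-7-bromo-2,2-dimethyl-3a,4,5,7a-tetrahydro-1,3-benzodioxole-4,5-diol
Product: 5 (3aS,4R,5R,7aS)-7-bromo-4-[(4-methoxybenzyl)oxy]-2,2-dimethyl-3a,4,5,7a-tetrahydro-1,3-benzodioxol-5-ol, via dibutylstannylene acetal 4 (not isolated)
Conditions: Bu2SnO, PhMe, reflux (Dean–Stark); then PMBCl, Bu4NI (cat.), 90 °C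
Reagents that add atoms: 4-methoxybenzyl chloride COc1ccc(CCl)cc1; dibutyltin oxide CCCC[Sn](=O)CCCC (its atoms stay only in 4)
Why: Tin-acetal mediated regioselective O-alkylation should place PMB on O4, because in the half-chair that holds the C6 oxygen pseudoaxial (A1,2 strain with Br) O4 is the equatorial, doubly flanked oxygen of the cis-diol, the position a stannylene activates (cf. 3-O-alkylation of galactoside 3,4-diols), leaving the allylic O3–H free.

Step 4
Reactants: 5 (3aS,4R,5R,7aS)-7-bromo-4-[(4-methoxybenzyl)oxy]-2,2-dimethyl-3a,4,5,7a-tetrahydro-1,3-benzodioxol-5-ol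
Product: 6 (3aS,4R,5R,7aS)-7-bromo-5-methoxy-4-[(4-methoxybenzyl)oxy]-2,2-dimethyl-3a,4,5,7a-tetrahydro-1,3-benzodioxole
Conditions: NaH, MeI, THF, 0 °C to rt
Reagents that add atoms: iodomethane CI
Why: Williamson etherification of the only free hydroxyl installs the C3 methyl ether with no stereocentre involved.

Step 5
Reactants: 6 (3aS,4R,5R,7aS)-7-bromo-5-methoxy-4-[(4-methoxybenzyl)oxy]-2,2-dimethyl-3a,4,5,7a-tetrahydro-1,3-benzodioxole
Product: 7 (1S,2S,3S,6R)-4-bromo-6-methoxycyclohex-4-ene-1,2,3-triol
Conditions: TFA/H2O (9:1), CH2Cl2, 0 °C to rt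
Reagents that add atoms: none
Why: Aqueous acid should hydrolyse the isopropylidene acetal and solvolyse the PMB ether (stabilised 4-methoxybenzyl cation) in one operation, while the methyl ether and the vinyl bromide are inert to acidolysis.

Step 6
Reactants: 7 (1S,2S,3S,6R)-4-bromo-6-methoxycyclohex-4-ene-1,2,3-triol
Product: 8 (1S,2S,5R,6R)-3-bromo-2,6-dihydroxy-5-methoxycyclohex-3-en-1-yl benzoate
Conditions: Ph2BOCH2CH2NH2 (10 mol %), BzCl (1.1 equiv), iPr2NEt, MeCN, 0 °C to rt
Reagents that add atoms: benzoyl chloride O=C(Cl)c1ccccc1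
Why: Diarylborinic acid-catalysed regioselective acylation should bind the only cis-1,2-diol (O5/O6) as a tetracoordinate borinate and benzoylate its equatorial oxygen O5 (cf. 3-O-acylation of fuco- and galactopyranosides), the pseudoaxial O6 beside the C–Br carbon and the unbound O4 reacting much more slowly.

Step 7
Reactants: 9 (tributylstannyl)methanol
Product: 10 (tributylstannyl)methyl benzoate
Conditions: BzCl, pyridine, DMAP (cat.), CH2Cl2, 0 °C
Reagents that add atoms: benzoyl chloride O=C(Cl)c1ccccc1
Why: Standard DMAP-catalysed O-acylation of a primary alcohol, to which the C–Sn bond is inert.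

Step 8
Reactants: 8 (1S,2S,5R,6R)-3-bromo-2,6-dihydroxy-5-methoxycyclohex-3-en-1-yl benzoate; 10 (tributylstannyl)methyl benzoate
Product: 11 [(3R,4R,5R,6R)-5-(benzoyloxy)-4,6-dihydroxy-3-methoxycyclohex-1-en-1-yl]methyl benzoate
Conditions: Pd2(dba)3 (5 mol %), AsPh3 (20 mol %), CuI (10 mol %), NMP, 60 °C; aqueous KF work-up
Reagents that add atoms: none
Why: Pd(0) should insert into the C1–Br bond of 8 (its only carbon–halogen bond), Cu(I) should relay the benzoyloxymethyl group from tin to palladium, and reductive elimination then forms the C1(sp2)–CH2 bond with the alkene left in place. The closest known reaction type is the Stille coupling of α-oxygenated methylstannanes (hydroxymethyl- and acyloxyalkyl-stannanes) with alkenyl halides. No ring is closed and no stereocentre is created; C3–C6 are spectators, fixed by the configuration of 1 and by the anti osmylation of step 2. The step needs chemoselectivity towards two free hydroxyls and a migration-prone C5 benzoate, and group selectivity on tin (CH2OBz over butyl): the neutral, base-free conditions should secure the first, and the α-oxygen together with Cu(I)/AsPh3 acceleration of transmetalation the second. The weakly donating arsine and the moderate temperature are chosen so that Pd(0) does not ionise the allylic benzoate of the product.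

Compound list
1 | (1S,2S)-3-bromocyclohexa-3,5-diene-1,2-diol | O[C@H]1C=CC=C(Br)[C@H]1O | starting material
2 | (3aS,7aS)-4-bromo-2,2-dimethyl-3a,7a-dihydro-1,3-benzodioxole | CC1(C)O[C@H]2C=CC=C(Br)[C@H]2O1 | intermediate
3 | (3aS,4R,5R,7aS)-7-bromo-2,2-dimethyl-3a,4,5,7a-tetrahydro-1,3-benzodioxole-4,5-diol | CC1(C)O[C@H]2[C@H](O)[C@H](O)C=C(Br)[C@H]2O1 | intermediate
4 | dibutylstannylene acetal of 3 (2,2-dibutyl-1,3,2-dioxastannolane across O3/O4, acetonide on O5/O6 retained) | CC1(C)O[C@H]2[C@@H]3O[Sn](CCCC)(CCCC)O[C@@H]3C=C(Br)[C@H]2O1 | intermediate (not isolated)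
5 | (3aS,4R,5R,7aS)-7-bromo-4-[(4-methoxybenzyl)oxy]-2,2-dimethyl-3a,4,5,7a-tetrahydro-1,3-benzodioxol-5-ol | CC1(C)O[C@H]2[C@H](OCc3ccc(OC)cc3)[C@H](O)C=C(Br)[C@H]2O1 | intermediate
6 | (3aS,4R,5R,7aS)-7-bromo-5-methoxy-4-[(4-methoxybenzyl)oxy]-2,2-dimethyl-3a,4,5,7a-tetrahydro-1,3-benzodioxole | CC1(C)O[C@H]2[C@H](OCc3ccc(OC)cc3)[C@H](OC)C=C(Br)[C@H]2O1 | intermediate
7 | (1S,2S,3S,6R)-4-bromo-6-methoxycyclohex-4-ene-1,2,3-triol | CO[C@@H]1C=C(Br)[C@@H](O)[C@@H](O)[C@@H]1O | intermediate
8 | (1S,2S,5R,6R)-3-bromo-2,6-dihydroxy-5-methoxycyclohex-3-en-1-yl benzoate | CO[C@@H]1C=C(Br)[C@@H](O)[C@@H](OC(=O)c2ccccc2)[C@@H]1O | intermediate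
9 | (tributylstannyl)methanol | CCCC[Sn](CCCC)(CCCC)CO | starting material
10 | (tributylstannyl)methyl benzoate | CCCC[Sn](CCCC)(CCCC)COC(=O)c1ccccc1 | intermediate
11 | [(3R,4R,5R,6R)-5-(benzoyloxy)-4,6-dihydroxy-3-methoxycyclohex-1-en-1-yl]methyl benzoate | CO[C@@H]1C=C(COC(=O)c2ccccc2)[C@@H](O)[C@@H](OC(=O)c2ccccc2)[C@@H]1O | target

Total step count: 8. Longest linear sequence: 7 (steps 1–6 and 8); step 7 prepares the coupling partner.

Steps most likely to fail

Step 8. Transfer of an sp3 group from tin is slow, so butyl transfer or protodebromination may overtake it, and Pd(0) may ionise the allylic benzoate once it has formed. Fallback: the one-carbon unit is brought in as carbon monoxide while the ring is still fully protected. Setting out from 6, Pd-catalysed methoxycarbonylation (Pd(OAc)2, dppp, CO 1 atm, MeOH, Et3N, DMF, 70 °C) should give the unsaturated methyl ester F1. DIBAL-H (CH2Cl2, −78 °C) should reduce it to the allylic alcohol F2, and TFA/H2O should release the tetraol F3. Tin-acetal mediated double benzoylation (Bu2SnO, MeOH, reflux; then 2.1 equiv BzCl, dioxane, rt), the analogue of the 3,6-di-O-benzoylation of galactopyranosides, should acylate the primary hydroxyl and O5 and return to the route at 11.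

Step 3. Regiochemical leakage is the concern: alkylation of the allylic O3, or of both oxygens of the tin acetal. Fallback: the two hydroxyls are told apart by size instead of by tin coordination. Setting out from 3, TBDPSCl/imidazole (DMF, 0 °C) should silylate the unflanked allylic O3–H to give the silyl ether F4. 4-Methoxybenzyl trichloroacetimidate with catalytic La(OTf)3 (PhMe, rt) should then etherify O4–H under non-basic conditions that exclude silyl migration, giving the bis-ether F5. TBAF (THF, 0 °C) should remove the silyl group and return to the route at 5.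

Step 6. Over-acylation at O4 or O6 and base-induced benzoyl migration from O5 to its neighbours are the concerns. Fallback: O4 stays blocked while the benzoate is introduced. Setting out from 6, aqueous acetic acid (AcOH/H2O 4:1, 50 °C) should hydrolyse only the acetonide to give the PMB-protected cis-diol F6. With a single cis-diol left, tin-acetal mediated benzoylation (Bu2SnO; then BzCl, rt) should give the O5 benzoate F7. DDQ (CH2Cl2/pH 7 buffer) should then remove the PMB group under neutral conditions and return to the route at 8.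

Further compounds
F1 | step 8 | methyl ester (CO2Me in place of Br of 6) | CC1(C)O[C@H]2[C@H](OCc3ccc(OC)cc3)[C@H](OC)C=C(C(=O)OC)[C@H]2O1
F2 | step 8 | allylic alcohol (CH2OH in place of Br of 6) | CC1(C)O[C@H]2[C@H](OCc3ccc(OC)cc3)[C@H](OC)C=C(CO)[C@H]2O1
F3 | step 8 | tetraol, 4-(hydroxymethyl)-6-methoxycyclohex-4-ene-1,2,3-triol with the configuration of 7 | CO[C@@H]1C=C(CO)[C@@H](O)[C@@H](O)[C@@H]1O
F4 | step 3 | O3 tert-butyldiphenylsilyl ether of 3 | CC1(C)O[C@H]2[C@H](O)[C@H](O[Si](c3ccccc3)(c3ccccc3)C(C)(C)C)C=C(Br)[C@H]2O1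
F5 | step 3 | O3 tert-butyldiphenylsilyl, O4 4-methoxybenzyl bis-ether of 3 | CC1(C)O[C@H]2[C@H](OCc3ccc(OC)cc3)[C@H](O[Si](c3ccccc3)(c3ccccc3)C(C)(C)C)C=C(Br)[C@H]2O1
F6 | step 6 | O4 4-methoxybenzyl ether of triol 7 | CO[C@@H]1C=C(Br)[C@@H](O)[C@@H](O)[C@@H]1OCc2ccc(OC)cc2
F7 | step 6 | O4 4-methoxybenzyl ether of benzoate 8 | CO[C@@H]1C=C(Br)[C@@H](O)[C@@H](OC(=O)c2ccccc2)[C@@H]1OCc2ccc(OC)cc2
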